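**Retrosynthetic overview**

1. Target 12 ⇐ 11 (Si–O cleavage) ⇐ 10 (1,2-reduction of the formyl group on C3) ⇐ 7 (α,β-desaturation that creates C3=C4). Locants are those of the target dihydronaphthalene.
2. 7 ⇐ aldehyde 3 + cinnamyl silyl ether 6 by a one-flask [4+2] annulation that forms C2–C3 and C1–C8a: enantioselective organo-SOMO catalysis (enamine radical cation, addition to the styrene, oxidation to the benzylic cation, Friedel–Crafts closure).
3. Enabling feature: ring A is a twofold-symmetric 3,4,5-trimethoxyphenyl group whose two equivalent ortho C–H carbons (future C8a) are each ortho and para to a methoxy group and lie three bonds from the aldehyde α-carbon (future C3). The para-methoxy group of ring C stabilises radical and cation at the future C1.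
4. Ring order: rings A and C are purchased; ring B is the only ring formed (step 4). 3 comes from aryl iodide 1 and allyl alcohol 2, and 6 from cinnamate 4.

Key step: step 4

Assumption: the shielded face of the enamine radical cation and the anti (C2/C3-trans) course of the radical addition are assigned by analogy. Whichever C3-epimer of 7 prevails, the catalyst enantiomer is chosen so that C1 and C2 have the configuration shown, the C2-epimers are separated at the stage of 7, and C3 becomes planar in step 5.

**Step 1**
Reactants: 1 5-iodo-1,2,3-trimethoxybenzene; 2 prop-2-en-1-ol (allyl alcohol)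
Product: 3 3-(3,4,5-trimethoxyphenyl)propanal
Conditions: Pd(OAc)2 (3 mol %), n-Bu4NCl, NaHCO3, DMF, 40 °C
Reagents that add atoms: none
Why: Heck arylation of allyl alcohol under ligand-free phase-transfer conditions should place the aryl group on the terminal carbon, and β-hydride elimination toward the carbinol carbon followed by enol–aldehyde tautomerism gives the saturated aldehyde directly.

**Step 2**
Reactants: 4 methyl (E)-3-(3,4-dimethoxyphenyl)prop-2-enoate
Product: 5 (E)-3-(3,4-dimethoxyphenyl)prop-2-en-1-ol
Conditions: i-Bu2AlH (2.3 equiv), CH2Cl2, −78 °C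
Reagents that add atoms: none
Why: 1,2-reduction of the conjugated ester by the aluminium hydride at low temperature should give the allylic alcohol with the E double bond intact.

**Step 3**
Reactants: 5 (E)-3-(3,4-dimethoxyphenyl)prop-2-en-1-ol
Product: 6 tert-butyl{[(E)-3-(3,4-dimethoxyphenyl)prop-2-en-1-yl]oxy}dimethylsilane
Conditions: TBSCl, imidazole, DMF, rt
Reagents that add atoms: tert-butyldimethylsilyl chloride, CC(C)(C)[Si](C)(C)Cl
Why: standard silylation of the primary allylic alcohol; a silyl ether is chosen because, unlike an ester, it cannot capture the benzylic cation of step 4 by neighbouring-group participation and it should survive the mildly acidic oxidative medium.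

**Step 4**
Reactants: 3 3-(3,4,5-trimethoxyphenyl)propanal; 6 tert-butyl{[(E)-3-(3,4-dimethoxyphenyl)prop-2-en-1-yl]oxy}dimethylsilane
Product: 7 (2S,3S,4R)-3-{[tert-butyl(dimethyl)silyl]oxymethyl}-4-(3,4-dimethoxyphenyl)-5,6,7-trimethoxy-1,2,3,4-tetrahydronaphthalene-2-carbaldehyde
Conditions: (2R,5R)-5-benzyl-2-tert-butyl-3-methylimidazolidin-4-one trifluoroacetate (20 mol %), [Fe(phen)3](SbF6)3 (phen = 1,10-phenanthroline, 2.5 equiv), Na2HPO4, H2O (2 equiv), acetone, −30 °C; 6 in twofold excess; C2-epimers separated by chromatography
Reagents that add atoms: none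
Why: Mechanism: 3 condenses with the imidazolidinone to an enamine that [Fe(phen)3](SbF6)3 (trivalent iron) oxidizes to a 3π-electron radical cation, whose α-carbon (future C3) adds to the silyloxymethyl-bearing alkene carbon of 6 (future C2); a second one-electron oxidation turns the resulting 3,4-dimethoxybenzylic radical into the cation at C1 (radical–polar crossover), an ortho carbon of ring A (future C8a) attacks it, and proton loss and iminium hydrolysis release 7 and the catalyst. The closest known reaction type is the enantioselective organo-SOMO [4+2] cascade of 3-arylpropanals with styrenes, and addition of such radical cations to the substituted carbon of a 1,2-disubstituted styrene is the first event of the known α-vinylation with styryl trifluoroborates. Ring B closes as a six-membered ring by cationic Friedel–Crafts alkylation, 6-endo with respect to the attacked arene π-bond. C3 is set by the catalyst, whose benzyl group shields one face of the radical cation; C2 is set relative to C3 in the open, staggered transition state of the radical addition; C1 is set relative to C2 in the chair-like cation cyclization, which should place the aryl group trans to the silyloxymethyl group whatever the alkene geometry. The step needs oxidation of the enamine in preference to the electron-rich styrene, which the mild outer-sphere oxidant and the low oxidation potential of the enamine should secure, and radical attack at the alkene carbon remote from ring C, which formation of the benzylic radical secures; the ring closure poses no regiochemical question because the two ortho positions of ring A are equivalent and each is ortho and para to a methoxy group.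

**Step 5**
Reactants: 7 (2S,3S,4R)-3-{[tert-butyl(dimethyl)silyl]oxymethyl}-4-(3,4-dimethoxyphenyl)-5,6,7-trimethoxy-1,2,3,4-tetrahydronaphthalene-2-carbaldehyde
Product: 10 (3S,4R)-3-{[tert-butyl(dimethyl)silyl]oxymethyl}-4-(3,4-dimethoxyphenyl)-5,6,7-trimethoxy-3,4-dihydronaphthalene-2-carbaldehyde, via α-phenylselanyl aldehyde 8 (not isolated), via selenoxide 9 (not isolated)
Conditions: N-(phenylseleno)phthalimide, pyrrolidine (20 mol %), CH2Cl2, rt; then NaIO4, NaHCO3, THF–H2O, 0 °C to rt
Reagents that add atoms: none
Why: enamine-mediated α-selenenylation of the α-branched aldehyde followed by periodate oxidation and selenoxide syn-elimination should erase the C3 stereocentre and give the enal, the elimination taking one of the two benzylic C4 hydrogens (arene-conjugated alkene) rather than the single hindered C2 hydrogen, so that C1 and C2 stay untouched.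

**Step 6**
Reactants: 10 (3S,4R)-3-{[tert-butyl(dimethyl)silyl]oxymethyl}-4-(3,4-dimethoxyphenyl)-5,6,7-trimethoxy-3,4-dihydronaphthalene-2-carbaldehyde
Product: 11 [(3S,4R)-3-{[tert-butyl(dimethyl)silyl]oxymethyl}-4-(3,4-dimethoxyphenyl)-5,6,7-trimethoxy-3,4-dihydronaphthalen-2-yl]methanol
Conditions: i-Bu2AlH (1.3 equiv), CH2Cl2, −78 °C
Reagents that add atoms: none
Why: 1,2-reduction of the aryl-conjugated enal by the aluminium hydride at low temperature should give the allylic alcohol without touching the trisubstituted alkene or the silyl ether.

**Step 7**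
Reactants: 11 [(3S,4R)-3-{[tert-butyl(dimethyl)silyl]oxymethyl}-4-(3,4-dimethoxyphenyl)-5,6,7-trimethoxy-3,4-dihydronaphthalen-2-yl]methanol
Product: 12 [(1R,2S)-1-(3,4-dimethoxyphenyl)-6,7,8-trimethoxy-1,2-dihydronaphthalene-2,3-diyl]dimethanol (target)
Conditions: n-Bu4NF, THF, 0 °C to rt
Reagents that add atoms: none
Why: fluoride-mediated cleavage of the silyl ether should release the second primary alcohol under non-acidic conditions that leave the allylic and doubly benzylic positions and both stereocentres untouched.

**Compound list**

1 | 5-iodo-1,2,3-trimethoxybenzene | COc1cc(I)cc(OC)c1OC | starting material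
2 | prop-2-en-1-ol (allyl alcohol) | C=CCO | starting material
3 | 3-(3,4,5-trimethoxyphenyl)propanal | COc1cc(CCC=O)cc(OC)c1OC | intermediate
4 | methyl (E)-3-(3,4-dimethoxyphenyl)prop-2-enoate | COc1ccc(/C=C/C(=O)OC)cc1OC | starting material
5 | (E)-3-(3,4-dimethoxyphenyl)prop-2-en-1-ol | COc1ccc(/C=C/CO)cc1OC | intermediate
6 | tert-butyl{[(E)-3-(3,4-dimethoxyphenyl)prop-2-en-1-yl]oxy}dimethylsilane | COc1ccc(/C=C/CO[Si](C)(C)C(C)(C)C)cc1OC | intermediate
7 | (2S,3S,4R)-3-{[tert-butyl(dimethyl)silyl]oxymethyl}-4-(3,4-dimethoxyphenyl)-5,6,7-trimethoxy-1,2,3,4-tetrahydronaphthalene-2-carbaldehyde (aryl, silyloxymethyl and formyl groups all-trans) | COc1ccc([C@@H]2c3c(cc(OC)c(OC)c3OC)C[C@H](C=O)[C@H]2CO[Si](C)(C)C(C)(C)C)cc1OC | intermediate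
8 | α-phenylselanyl aldehyde: 7 with PhSe in place of the hydrogen on the formyl-bearing carbon (that carbon as a mixture; the carbons bearing the silyloxymethyl and aryl groups as in 7) | COc1ccc([C@@H]2c3c(cc(OC)c(OC)c3OC)CC(C=O)([Se]c4ccccc4)[C@H]2CO[Si](C)(C)C(C)(C)C)cc1OC | intermediate
9 | selenoxide of 8 (same stereochemical description) | COc1ccc([C@@H]2c3c(cc(OC)c(OC)c3OC)CC(C=O)([Se](=O)c4ccccc4)[C@H]2CO[Si](C)(C)C(C)(C)C)cc1OC | intermediate
10 | (3S,4R)-3-{[tert-butyl(dimethyl)silyl]oxymethyl}-4-(3,4-dimethoxyphenyl)-5,6,7-trimethoxy-3,4-dihydronaphthalene-2-carbaldehyde | COc1ccc([C@@H]2c3c(cc(OC)c(OC)c3OC)C=C(C=O)[C@H]2CO[Si](C)(C)C(C)(C)C)cc1OC | intermediate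
11 | [(3S,4R)-3-{[tert-butyl(dimethyl)silyl]oxymethyl}-4-(3,4-dimethoxyphenyl)-5,6,7-trimethoxy-3,4-dihydronaphthalen-2-yl]methanol | COc1ccc([C@@H]2c3c(cc(OC)c(OC)c3OC)C=C(CO)[C@H]2CO[Si](C)(C)C(C)(C)C)cc1OC | intermediate
12 | [(1R,2S)-1-(3,4-dimethoxyphenyl)-6,7,8-trimethoxy-1,2-dihydronaphthalene-2,3-diyl]dimethanol | COc1ccc([C@@H]2c3c(cc(OC)c(OC)c3OC)C=C(CO)[C@H]2CO)cc1OC | target

**Step count and risks**

Total steps: 7. Longest linear sequence: 6 (steps 2, 3, 4, 5, 6, 7).

Most likely to fail:

1. Step 4. The radical addition to the 1,2-disubstituted, electron-rich alkene may be slow relative to direct oxidation of 6. The cascade may also be interrupted after the first C–C bond, with the benzylic radical or cation captured before ring closure. Facial discrimination at the alkene carbon may be low, which costs material when the C2-epimers are separated. The fallback decouples the two bond formations and sets out from 3 and 6. The same imidazolidinone salt with (NH4)2Ce(NO3)6 and NaHCO3 in DME at −40 °C runs the known carbo-oxidation of styrenes, in which the benzylic radical is captured as its nitrate ester. This should give (2S,3S)-3-{[tert-butyl(dimethyl)silyl]oxymethyl}-4-(3,4-dimethoxyphenyl)-4-(nitrooxy)-2-[(3,4,5-trimethoxyphenyl)methyl]butanal F1 as a mixture at the nitrate-bearing carbon, which is purified. Solvolysis in hexafluoroisopropanol at room temperature then ionizes the benzylic nitrate and closes ring B by Friedel–Crafts alkylation, which returns to the route at 7.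

2. Step 5. Enamine formation and selenenylation at the hindered, fully substituted α-carbon may stall. The selenoxide may eliminate toward C2 and erase that stereocentre. Ring B may be dehydrogenated further to the naphthalene during the oxidation. The fallback replaces the selenoxide elimination by a palladium-enolate β-hydride elimination (Saegusa–Ito oxidation) and sets out from 7. TMSOTf and Et3N in CH2Cl2 at 0 °C should give the enol ether (3S,4R)-3-{[tert-butyl(dimethyl)silyl]oxymethyl}-4-(3,4-dimethoxyphenyl)-5,6,7-trimethoxy-2-[(trimethylsilyloxy)methylidene]-1,2,3,4-tetrahydronaphthalene F2. Treatment with Pd(OAc)2 (divalent palladium) in MeCN–DMSO at room temperature then returns to the route at 10.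

3. Step 1. β-Hydride elimination toward the aryl-bearing carbon would give the cinnamyl alcohol. Reversed insertion regiochemistry would give the branched aldehyde. Base-promoted aldol self-condensation may consume 3. The fallback builds the aldehyde by redox adjustment of an ester and sets out from 1. Heck coupling with methyl acrylate (Pd(OAc)2, P(o-tol)3, Et3N, MeCN, 80 °C) should give methyl (E)-3-(3,4,5-trimethoxyphenyl)prop-2-enoate F3. Hydrogenation (H2, Pd/C, EtOAc) gives methyl 3-(3,4,5-trimethoxyphenyl)propanoate F4. Partial reduction with i-Bu2AlH (1.05 equiv, toluene, −78 °C) returns to the route at 3.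

**Further compounds**

F1 | step 4 | (2S,3S)-3-{[tert-butyl(dimethyl)silyl]oxymethyl}-4-(3,4-dimethoxyphenyl)-4-(nitrooxy)-2-[(3,4,5-trimethoxyphenyl)methyl]butanal (mixture at C4) | COc1ccc(C(O[N+](=O)[O-])[C@H](CO[Si](C)(C)C(C)(C)C)[C@@H](C=O)Cc2cc(OC)c(OC)c(OC)c2)cc1OC
F2 | step 5 | (3S,4R)-3-{[tert-butyl(dimethyl)silyl]oxymethyl}-4-(3,4-dimethoxyphenyl)-5,6,7-trimethoxy-2-[(trimethylsilyloxy)methylidene]-1,2,3,4-tetrahydronaphthalene | COc1ccc([C@@H]2c3c(cc(OC)c(OC)c3OC)CC(=CO[Si](C)(C)C)[C@H]2CO[Si](C)(C)C(C)(C)C)cc1OC
F3 | step 1 | methyl (E)-3-(3,4,5-trimethoxyphenyl)prop-2-enoate | COc1cc(/C=C/C(=O)OC)cc(OC)c1OC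
F4 | step 1 | methyl 3-(3,4,5-trimethoxyphenyl)propanoate | COc1cc(CCC(=O)OC)cc(OC)c1OC
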